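**Retrosynthetic overview** (target locants: C1/C4 = CH–OBz, C2=C3, C5 = CH–OH, C6 = C(OH)CH2OH)
1. Target ⇐ acetonide hydrolysis of a trans-fused 1,3-dioxane/cyclohexene that masks only 5-OH and the CH2OH.
2. Cyclohexene C2=C3 ⇐ ring-closing metathesis of a 1,7-diene that already carries both allylic benzoates.
3. Key bond C1–C6 ⇐ γ-benzoyloxyallyl-indium (acrolein with its carbonyl carbon made nucleophilic, an α-acyloxy carbanion equivalent) added to the ketone of a 4-substituted 1,3-dioxan-5-one. This one step sets the quaternary carbinol and the adjacent benzoate carbon.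
4. Ketone ⇐ anti-aldol of 2,2-dimethyl-1,3-dioxan-5-one with acrolein (C4–C5 bond), then lipase resolution that installs the C4 benzoate.
5. Ring order: the dioxane is bought with the starting ketone, the cyclohexene is the only ring made (metathesis), and the dioxane is opened last.

Assumption: racemic compounds carry the prefix rac- and are written with the SMILES of the enantiomer that is carried forward; organoindium species are drawn as monomeric dibromides.

**Step 1**
Reactants: 1 2,2-dimethyl-1,3-dioxan-5-one; 2 acrolein (prop-2-enal)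
Product: 5 rac-(4R)-4-[(1R)-1-hydroxyprop-2-en-1-yl]-2,2-dimethyl-1,3-dioxan-5-one (anti aldol), via boron enolate 3 (not isolated), via boron aldolate 4 (not isolated)
Conditions: Cy2BCl, Et3N, CH2Cl2/Et2O, −78 °C; then 2, −78 → −20 °C; H2O2, pH 7 buffer, MeOH, 0 °C
Reagents that add atoms: none
Why: Boron-mediated aldol reaction in which the ring-locked E-enolate 3 adds 1,2 to acrolein through a Zimmerman–Traxler chair, setting the two new stereocentres anti (4R*,1′R*, racemic) and avoiding conjugate addition.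

**Step 2**
Reactants: 5 rac-(4R)-4-[(1R)-1-hydroxyprop-2-en-1-yl]-2,2-dimethyl-1,3-dioxan-5-one
Product: 6 (1R)-1-[(4R)-2,2-dimethyl-5-oxo-1,3-dioxan-4-yl]prop-2-en-1-yl benzoate
Conditions: Burkholderia cepacia lipase (immobilised), vinyl benzoate (3 equiv), MTBE, 4 Å MS, 35 °C, stopped at ca. 45% conversion; chromatography
Reagents that add atoms: vinyl benzoate, C=COC(=O)c1ccccc1
Why: Lipase-catalysed kinetic resolution by transesterification (Kazlauskas rule, vinyl as medium and the dioxanone ring as large group, so the 1′R carbinol is acylated); because 5 is a single diastereomer this gives the 4R,1′R benzoate, the 4S,1′S alcohol stays behind and is separated, and the base-free medium avoids β-elimination.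

**Step 3**
Reactants: 2 acrolein (prop-2-enal); 7 benzoyl bromide
Product: 8 3-bromoprop-1-en-1-yl benzoate (E/Z mixture)
Conditions: ZnCl2 (cat.), CH2Cl2, −20 → 0 °C
Reagents that add atoms: none
Why: ZnCl2-catalysed 1,4-addition of the acyl bromide across acrolein (O-acylation, bromide to the β-carbon) gives the 3-bromopropenyl ester; the E/Z ratio does not matter because the derived allylindium equilibrates.

**Step 4**
Reactants: 6 (1R)-1-[(4R)-2,2-dimethyl-5-oxo-1,3-dioxan-4-yl]prop-2-en-1-yl benzoate; 8 3-bromoprop-1-en-1-yl benzoate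
Product: 11 (1S)-1-[(4R,5S)-4-[(1R)-1-(benzoyloxy)prop-2-en-1-yl]-5-hydroxy-2,2-dimethyl-1,3-dioxan-5-yl]prop-2-en-1-yl benzoate, via allylindium reagent 9 (not isolated), via indium alkoxide 10 (not isolated)
Conditions: In powder (1.5 equiv), 8 (2 equiv), THF, 0 °C → rt (Barbier mode); aq. NH4Cl
Reagents that add atoms: none
Why: Proposed new method: indium inserts into allylic bromide 8 to give γ-benzoyloxyallyl-indium 9, an acrolein unit whose carbonyl carbon has become nucleophilic, which adds through its oxygen-bearing carbon to the very electrophilic dioxanone carbonyl in a closed six-membered (Zimmerman–Traxler) transition state; attack is equatorial and trans to the C4 side chain (as hydrides and Grignard reagents behave with 4-substituted 1,3-dioxan-5-ones), which sets the axial tertiary alcohol at C5, and with the unsubstituted C6 arm axial and the benzoyloxy group equatorial in the chair the new benzoate carbon is formed 1S; the closest known reaction type is the indium- or zinc-mediated Barbier acyloxyallylation of aldehydes with 3-bromopropenyl esters.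

**Step 5**
Reactants: 11 (1S)-1-[(4R,5S)-4-[(1R)-1-(benzoyloxy)prop-2-en-1-yl]-5-hydroxy-2,2-dimethyl-1,3-dioxan-5-yl]prop-2-en-1-yl benzoate
Product: 12 (4aS,5S,8R,8aR)-4a-hydroxy-2,2-dimethyl-4a,5,8,8a-tetrahydro-4H-1,3-benzodioxine-5,8-diyl dibenzoate
Conditions: second-generation Grubbs catalyst (5 mol%), CH2Cl2 (0.005 M), 40 °C
Reagents that add atoms: none
Why: Ring-closing olefin metathesis of the two vinyl groups, which sit trans-diequatorial on the dioxane chair and close to the trans-fused cyclohexene with loss of ethene; the free tertiary hydroxyl and the benzoates are tolerated and no stereocentre is touched.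

**Step 6**
Reactants: 12 (4aS,5S,8R,8aR)-4a-hydroxy-2,2-dimethyl-4a,5,8,8a-tetrahydro-4H-1,3-benzodioxine-5,8-diyl dibenzoate
Product: 13 (1S,4R,5R,6R)-5,6-dihydroxy-6-(hydroxymethyl)cyclohex-2-ene-1,4-diyl dibenzoate (target)
Conditions: AcOH/H2O (4:1), 40 °C
Reagents that add atoms: none
Why: Mild acid-catalysed acetal hydrolysis removes the isopropylidene group without touching any stereocentre; weakly acidic, base-free conditions are chosen to suppress benzoate migration to the freed hydroxyl groups.

**Compound list**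
1 | 2,2-dimethyl-1,3-dioxan-5-one | CC1(C)OCC(=O)CO1 | starting material
2 | acrolein (prop-2-enal) | C=CC=O | starting material
3 | 2,2-dimethyl-4H-1,3-dioxin-5-yl dicyclohexylborinate (boron enolate) | CC1(C)OCC(OB(C2CCCCC2)C2CCCCC2)=CO1 | intermediate
4 | rac-(1R)-1-[(4R)-2,2-dimethyl-5-oxo-1,3-dioxan-4-yl]prop-2-en-1-yl dicyclohexylborinate (boron aldolate) | C=C[C@@H](OB(C1CCCCC1)C1CCCCC1)[C@H]1OC(C)(C)OCC1=O | intermediate
5 | rac-(4R)-4-[(1R)-1-hydroxyprop-2-en-1-yl]-2,2-dimethyl-1,3-dioxan-5-one | C=C[C@@H](O)[C@H]1OC(C)(C)OCC1=O | intermediate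
6 | (1R)-1-[(4R)-2,2-dimethyl-5-oxo-1,3-dioxan-4-yl]prop-2-en-1-yl benzoate | C=C[C@@H](OC(=O)c1ccccc1)[C@H]1OC(C)(C)OCC1=O | intermediate
7 | benzoyl bromide | O=C(Br)c1ccccc1 | starting material
8 | 3-bromoprop-1-en-1-yl benzoate (E/Z mixture) | O=C(OC=CCBr)c1ccccc1 | intermediate
9 | [3-(benzoyloxy)prop-2-en-1-yl]indium dibromide (trivalent indium, E/Z) | O=C(OC=CC[In](Br)Br)c1ccccc1 | intermediate
10 | dibromoindium alkoxide of 11 | C=C[C@@H](OC(=O)c1ccccc1)[C@H]1OC(C)(C)OC[C@]1(O[In](Br)Br)[C@@H](OC(=O)c1ccccc1)C=C | intermediate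
11 | (1S)-1-[(4R,5S)-4-[(1R)-1-(benzoyloxy)prop-2-en-1-yl]-5-hydroxy-2,2-dimethyl-1,3-dioxan-5-yl]prop-2-en-1-yl benzoate | C=C[C@@H](OC(=O)c1ccccc1)[C@H]1OC(C)(C)OC[C@]1(O)[C@@H](OC(=O)c1ccccc1)C=C | intermediate
12 | (4aS,5S,8R,8aR)-4a-hydroxy-2,2-dimethyl-4a,5,8,8a-tetrahydro-4H-1,3-benzodioxine-5,8-diyl dibenzoate (trans-fused) | O=C(O[C@H]1C=C[C@@H](OC(=O)c2ccccc2)[C@@H](OC(C)(C)OC3)[C@@]13O)c1ccccc1 | intermediate
13 | (1S,4R,5R,6R)-5,6-dihydroxy-6-(hydroxymethyl)cyclohex-2-ene-1,4-diyl dibenzoate | O=C(O[C@H]1C=C[C@@H](OC(=O)c2ccccc2)[C@@H](O)[C@]1(O)CO)c1ccccc1 | target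

**Count:** 6 steps in total; longest linear sequence 5 steps (steps 1, 2, 4, 5, 6); step 3 prepares the allyl reagent. Step 2 is a resolution, so its yield is capped at 50%.

**Steps most likely to fail, with fallbacks**

Step 4 (key addition). A γ-substituted allylindium may add slowly to a ketone, and if the Z-configured, ester-chelated allylindium reacts instead, the benzoate carbon would come out epimeric. The fallback separates bond formation from stereocontrol and sets out from 6. Lithiated methoxyallene (methoxyallene, n-BuLi, THF, −78 °C), an acyl-anion equivalent of acrolein, adds to the ketone trans to the C4 side chain to give the methoxyallenyl carbinol F1. Brief treatment with dilute H2SO4 in acetone at 0 °C hydrolyses the enol ether to the vinyl ketone F2. Second-generation Grubbs catalyst (CH2Cl2, 40 °C) closes it to the bicyclic enone F3. Luche reduction (NaBH4, CeCl3·7H2O, MeOH, −78 °C) should deliver hydride to the face opposite the axial tertiary hydroxyl and give the bicyclic allylic alcohol F4. BzCl, pyridine and DMAP then acylate only the secondary hydroxyl, and the route is rejoined at 12.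

Step 2 (lipase resolution). The bulky ketone and the slow acyl donor vinyl benzoate may give poor rate or selectivity. The fallback sets out from 5. A Sharpless kinetic resolution (Ti(OiPr)4, D-(−)-diisopropyl tartrate, t-BuOOH 0.6 equiv, 4 Å MS, CH2Cl2, −20 °C) oxidises the unwanted 4S,1′S enantiomer to the epoxy alcohol F6 and leaves the enantiopure alcohol F5. BzCl and pyridine in CH2Cl2 at 0 °C convert F5 into 6.

Step 5 (metathesis). Two electron-poor allylic benzoate alkenes must close to a strained trans-fused bicycle, which may be slow or lead to dimers. The fallback sets out from 11. The acetonide is removed first (AcOH/H2O 4:1, 40 °C) to give the acyclic tetraol dibenzoate F7. Its conformationally free chain is then closed with second-generation Grubbs catalyst (CH2Cl2, 40 °C) to give 13 directly.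

**Further compounds**
F1 | step 4 | (1R)-1-[(4R,5R)-5-hydroxy-5-(1-methoxypropa-1,2-dien-1-yl)-2,2-dimethyl-1,3-dioxan-4-yl]prop-2-en-1-yl benzoate | C=C[C@@H](OC(=O)c1ccccc1)[C@H]1OC(C)(C)OC[C@]1(O)C(OC)=C=C
F2 | step 4 | (1R)-1-[(4R,5R)-5-hydroxy-2,2-dimethyl-5-(prop-2-enoyl)-1,3-dioxan-4-yl]prop-2-en-1-yl benzoate | C=C[C@@H](OC(=O)c1ccccc1)[C@H]1OC(C)(C)OC[C@]1(O)C(=O)C=C
F3 | step 4 | (4aR,8R,8aR)-4a-hydroxy-2,2-dimethyl-5-oxo-4a,5,8,8a-tetrahydro-4H-1,3-benzodioxin-8-yl benzoate | O=C1C=C[C@@H](OC(=O)c2ccccc2)[C@@H](OC(C)(C)OC3)[C@@]13O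
F4 | step 4 | (4aS,5S,8R,8aR)-4a,5-dihydroxy-2,2-dimethyl-4a,5,8,8a-tetrahydro-4H-1,3-benzodioxin-8-yl benzoate | O[C@H]1C=C[C@@H](OC(=O)c2ccccc2)[C@@H](OC(C)(C)OC3)[C@@]13O
F5 | step 2 | (4R)-4-[(1R)-1-hydroxyprop-2-en-1-yl]-2,2-dimethyl-1,3-dioxan-5-one (single enantiomer) | C=C[C@@H](O)[C@H]1OC(C)(C)OCC1=O
F6 | step 2 | (4S)-4-[(S)-hydroxy[(2S)-oxiran-2-yl]methyl]-2,2-dimethyl-1,3-dioxan-5-one | C1O[C@@H]1[C@H](O)[C@@H]1OC(C)(C)OCC1=O
F7 | step 5 | (3S,4R,5R,6R)-4,5-dihydroxy-4-(hydroxymethyl)octa-1,7-diene-3,6-diyl dibenzoate | C=C[C@@H](OC(=O)c1ccccc1)[C@@H](O)[C@](O)(CO)[C@@H](OC(=O)c1ccccc1)C=C
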